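| setting | amber | ochre | flask |
|---|---|---|---|
| substrate | 0.067 M | 0.15 M | 0.10 M |
| reagent in the second phase | 0.13 M | 0.13 M | 0.130 M |
| remark | run made earlier | run made earlier |  |
| time |  |  | 10 h |
| volume of the second phase over the first |  |  | 0.50 |

- amber (time / h: target / %, substrate / %): 1.33: 3.7, 95.7; 2.50: 7.9, 90.2; 4.00: 10.6, 84.0; 5.00: 11.5, 80.5; 6.00: 11.9, 78.7; 8.00: 12.6, 75.4
- ochre (time / h: target / %, substrate / %): 0.667: 1.5, 98.0; 1.00: 2.4, 97.2; 2.00: 5.9, 93.0; 3.00: 7.5, 88.2; 5.00: 10.3, 83.2; 8.00: 11.7, 79.5

(scatter of a reading: 0.5 percentage points)

- in the second phase: reagent in the second phase; everything else is in the first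
- charges count per volume of the first phase; a concentration in a rate is the amount of a species over the volume of its own phase; every rate counts per litre of the first phase
- the numbers in the tables scatter by 0.5 percentage points (one standard deviation)
- the earlier runs hold the two phases in the same ratio of volumes as the flask asked about

- the target standing at 10 h, as a percentage of the substrate charged
- part of the substrate charged that has reacted at 10 h

Counting reagent against substrate cannot account for the slowing of the amber run. By 8.00 h the amber readings put the reagent spent on substrate and its products at 0.0245 M, less than the 0.13 M charged. This count supposes one reagent per substrate reacted and one more per substrate in the unaccounted remainder. On charges, the substrate of the flask is the limiting reagent, at 0.10 M, less than the 0.130 M of reagent.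

My own reckoning therefore supposes that reagent is also lost by a first-order step, with constant k′, beside its reaction with substrate, with constant k. Substrate then falls as k[reagent][substrate] and lost reagent grows as k′[reagent], so [reagent] cancels: the logarithm of substrate charged over substrate left rises in step with reagent lost.

Divide that logarithm by the reagent not spent in that count, and call the ratio the reach. That divisor holds reagent still unlost as well as reagent lost, so on this supposition the reach climbs towards k/k′ as the unlost part shrinks. Amber gives 2.68 M⁻¹ at 8.00 h. Ochre, with twice the substrate, gives 2.67 M⁻¹. At 5.00 h the two read 1.94 M⁻¹ and 1.94 M⁻¹.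

At each of these times the two readings agree, although the substrate charges differ. I expect its rise to slow, so at 10 h I take the midpoint between 2.68 M⁻¹ and the straight-line value 3.17 M⁻¹, which is 2.92 M⁻¹. If the flask spends reagent equal to 32.9% of its substrate charge in that count, the mean of the two runs at 8.00 h taken roughly, then my estimate is 24.7% of its substrate reacted.

The forecast gives 12.8% target (11.6% to 14%) and 25% reacted (22% to 28%), on its own ground: “Interpolating on log concentration”.

The flask gives 12.4% target, with 24.5% of the substrate reacted.

    reagent in the reaction phase → decomposed reagent (k = 0.00820 min⁻¹)
    reagent in the reaction phase + target → over-reacted product (k = 0.0810 M⁻¹ min⁻¹)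
    substrate + reagent in the reaction phase → target (k = 0.0280 M⁻¹ min⁻¹)
    reagent in the reaction phase ⇌ reagent in the second phase, rate k4*([reagent in the reaction phase] - [reagent in the second phase]/K4) per volume of the first phase (partition coefficient = 0.550, kL = 0.00160 min⁻¹)
    reagent in the reaction phase + target → over-reaction product (k = 0.0650 M⁻¹ min⁻¹)

At 10 h the flask has 5.13% of its reagent left in the second phase, and decomposed reagent stands at 63.4% of the reagent charged, while 75% of the substrate remains. The same flask read at 4.0 h takes amber's reach at 4.00 h, 1.51 M⁻¹, lower than the 2.68 M⁻¹ at 8.00 h, and with amber's spent share at that time this reach gives an estimate of 15.1% reacted. That neighbour stands at 15.5% reacted, with 28.9% of its reagent still in the second phase.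

Readings and results come from a simulation for substances that don't exist; the scatter is artificial.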